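A small charge of nucleophile, as in the elm run, leaves 67.2 % of the electrophile standing at 4.00 min, and I want to know what 0.600 mM leaves.

common to all: electrophile 5.0 × 10⁻⁴ M

| charge | nucleophile | free base | remark | time |
|---|---|---|---|---|
| elm | 0.30 mM (fed, over 80 s) | 0.75 mM | run made earlier |  |
| larch | 1.2 mM (fed, over 80 s) | 0.75 mM | run made earlier |  |
| flask | 0.600 mM (fed, over 80 s) | 0.750 mM |  | 15 min |

| run | time / min | electrophile / % | target / % |
|---|---|---|---|
| elm | 1.33 | 73.4 | 6.6 |
| elm | 4.00 | 67.2 | 0.3 |
| elm | 8.00 | 65.4 | 0.9 |
| elm | 10.0 | 63.5 | 0.3 |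
| elm | 15.0 | 61.9 | 0 |
| larch | 3.00 | 1.0 | 1.5 |
| larch | 6.00 | 0 | 0.4 |
| larch | 10.0 | 0.6 | 0 |
| larch | 12.0 | 1.5 | 0.8 |
| larch | 15.0 | 1.2 | 0 |

(readings scatter by 1 percentage point)

- part of the electrophile that has reacted at 15 min
- share of the unused nucleophile that is free and not bound as protonated nucleophile, at 15 min

- the numbers in the tables scatter with a standard deviation of 1 percentage point
- the earlier runs do not show how much of nucleophile is bound; that part of a forecast is a guess

From elm at that time I read 0.547: this is the reach r, the electrophile lost per nucleophile charged once the fast fall is over. With the free base charge held as in elm, and c_B and c_A the charges of nucleophile and electrophile, control changes hands where r·c_B/c_A crosses 100 %. Larch gives 131 %, and its electrophile reads 1.2 % at 15.0 min. This flask gives 65.6 %, so here the nucleophile is the limiting reagent. Elm still loses 5.3 percentage points by 15.0 min, so I hold 65.6 % as my low side.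

The forecast is higher than my figure: 70 % reacted (60 % to 82 %), with a free share of 30 % (8 % to 70 %), of which it says: “The free share is a guess”.

The flask gives 67.6 % reacted, inside the forecast's range, and a free share of 0.580 %, below that range.

    electrophile + nucleophile → acid set free + target (k = 97.0 M⁻¹ s⁻¹)
    nucleophile + acid set free ⇌ protonated nucleophile, settled at all times (K = 5.50 × 10⁶ M⁻¹)
    acid set free + free base ⇌ salt of the base (K = 2100 M⁻¹, k = 750 M⁻¹ s⁻¹)
    target → over-reaction product (k = 0.0550 s⁻¹)

Reckoned as if the whole nucleophile charge were there at once, the electrophile's half-life is 0.20 min, short against 15 min, yet 32 % of it stands in this flask at 15.0 min. At that time this flask holds 1.52 × 10⁻⁶ M of free nucleophile against 2.61 × 10⁻⁴ M of protonated nucleophile.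

In the neighbour flask with 2.0 × 10⁻⁴ M of electrophile, r·c_B/c_A is 164 %, past the crossing, so I expect the electrophile to go first. Computed, that flask has 100 % of its electrophile reacted, keeps 33 % of its nucleophile unbound, and has a free share of 50.1 %.

(The numbers in the tables are simulated for an exercise.)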